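**Assumption:** compounds 1, 4, 10, 11, 13 and all unnumbered reagents are bought. Core atoms carry oxolane locants: O1, C2 (bears the aryloxy-substituted ring), C3, C4, C5 (bears the 3,4-dimethoxyphenyl ring). The target is read as (2S,3R,4R,5S)-2,3-cis-3,4-trans-4,5-cis with a threo (1R,2R) side chain.

## Retrosynthetic overview

1. C2–aryl bond (last step): the anodically generated oxocarbenium ion 16 (from thioacetal 9) is trapped by arylzinc 17, which carries the finished side chain; this sets C2.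
2. 9 ⇐ lactol 8 ⇐ branch-selective hydroformylation of homoallylic alcohol 6; C3 is set by equilibration.
3. 6 ⇐ 3,4-dimethoxybenzaldehyde 4 + allenylstannane 3 from (R)-but-3-yn-2-ol 1; this sets C5 and C4.
4. 17 ⇐ aryl bromide 15 ⇐ Mitsunobu inversion of the lactamide-derived (S)-α-hydroxy ketone 12 with 4-bromo-2-methoxyphenol, then Felkin–Anh reduction.
5. Ring order: the oxolane is the only ring made. It closes once, as lactol 8 (step 5), and is then substituted twice at C2 (steps 6 and 10).

## Route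

Step 1
Reactants: 1 (R)-but-3-yn-2-ol
Product: 2 (R)-but-3-yn-2-yl methanesulfonate
Conditions: MsCl, Et3N, CH2Cl2, −78 to 0 °C
Reagents that add atoms: methanesulfonyl chloride, CS(=O)(=O)Cl
Why: O-sulfonylation; the C–O bond is not touched, so the bought (R) centre is kept.

Step 2
Reactants: 2 (R)-but-3-yn-2-yl methanesulfonate
Product: 3 (P)-tributyl(buta-1,2-dien-1-yl)stannane
Conditions: Bu3SnH, LDA, THF, 0 °C; CuBr·SMe2, −78 °C; then 2, −78 °C
Reagents that add atoms: tributyltin hydride, CCCC[SnH](CCCC)CCCC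
Why: Marshall anti-SN2′ stannylcupration of a propargylic mesylate; the bought centre is transferred into the (P) allene axis.

Step 3
Reactants: 3 (P)-tributyl(buta-1,2-dien-1-yl)stannane; 4 3,4-dimethoxybenzaldehyde
Product: 5 (1S,2R)-1-(3,4-dimethoxyphenyl)-2-methylbut-3-yn-1-ol
Conditions: BF3·OEt2, CH2Cl2, −78 °C; aq NaHCO3
Reagents that add atoms: none
Why: Marshall BF3-promoted anti-SE2′ allenylstannane addition through an open transition state gives the syn adduct; the axis returns to the former carbinol carbon as (2R) and controls (1S) (a dr of roughly 9:1 is expected, minor anti isomer removed by chromatography).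

Step 4
Reactants: 5 (1S,2R)-1-(3,4-dimethoxyphenyl)-2-methylbut-3-yn-1-ol
Product: 6 (1S,2R)-1-(3,4-dimethoxyphenyl)-2-methylbut-3-en-1-ol
Conditions: H2 (1 atm), Lindlar catalyst, quinoline, EtOAc, rt
Reagents that add atoms: none
Why: Lindlar semi-hydrogenation stops at the alkene; both stereocentres are untouched.

Step 5
Reactants: 6 (1S,2R)-1-(3,4-dimethoxyphenyl)-2-methylbut-3-en-1-ol
Product: 8 (3R,4R,5S)-5-(3,4-dimethoxyphenyl)-3,4-dimethyloxolan-2-ol, via hydroxy aldehyde 7 (not isolated)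
Conditions: Rh(acac)(CO)2 (2 mol %), Ph2POMe (10 mol %), 4 Å MS, CO/H2 (1:1, 40 bar), THF, 40 °C; then DBU (0.2 equiv), rt
Reagents that add atoms: carbon monoxide, [C-]#[O+]
Why: Directed branch-selective hydroformylation (the achiral phosphinite exchanges reversibly with the homoallylic OH and delivers Rh–H to the internal carbon); the aldehyde closes to the lactol, and DBU equilibrates C3 through the open aldehyde to the 3,4-trans isomer dictated by C4 and C5.

Step 6
Reactants: 8 (3R,4R,5S)-5-(3,4-dimethoxyphenyl)-3,4-dimethyloxolan-2-ol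
Product: 9 (3R,4R,5S)-5-(3,4-dimethoxyphenyl)-2-[(4-fluorophenyl)sulfanyl]-3,4-dimethyloxolane
Conditions: (4-FC6H4S)2, n-Bu3P, CH2Cl2, 0 °C to rt
Reagents that add atoms: bis(4-fluorophenyl) disulfide, Fc1ccc(SSc2ccc(F)cc2)cc1
Why: Hata-type redox condensation replaces the anomeric OH by ArS under neutral conditions; ring centres are untouched and the anomeric mixture is irrelevant.

Step 7
Reactants: 10 (S)-2-hydroxy-N,N-dimethylpropanamide; 11 (3,4-dimethoxyphenyl)magnesium bromide
Product: 12 (S)-1-(3,4-dimethoxyphenyl)-2-hydroxypropan-1-one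
Conditions: 11 (2.5 equiv), THF, −10 to 0 °C; aq NH4Cl
Reagents that add atoms: none
Why: Grignard acyl substitution on the tertiary amide; the first equivalent makes the alkoxide, which blocks enolisation of the lactate centre and over-addition, so (S) is kept.

Step 8
Reactants: 12 (S)-1-(3,4-dimethoxyphenyl)-2-hydroxypropan-1-one; 13 4-bromo-2-methoxyphenol
Product: 14 (R)-2-(4-bromo-2-methoxyphenoxy)-1-(3,4-dimethoxyphenyl)propan-1-one
Conditions: PPh3, DIAD, THF, 0 °C to rt
Reagents that add atoms: none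
Why: Mitsunobu etherification with SN2 inversion (S to R) at the lactate-derived carbon.

Step 9
Reactants: 14 (R)-2-(4-bromo-2-methoxyphenoxy)-1-(3,4-dimethoxyphenyl)propan-1-one
Product: 15 (1R,2R)-2-(4-bromo-2-methoxyphenoxy)-1-(3,4-dimethoxyphenyl)propan-1-ol
Conditions: n-Bu4NBH4, MeOH/CH2Cl2, −40 °C
Reagents that add atoms: none
Why: Felkin–Anh (polar, non-chelating counter-ion) hydride reduction; hydride adds anti to the aryloxy group and gives the threo (1R) alcohol, which can be purified at this small-fragment stage.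

Step 10
Reactants: 9 (3R,4R,5S)-5-(3,4-dimethoxyphenyl)-2-[(4-fluorophenyl)sulfanyl]-3,4-dimethyloxolane; 15 (1R,2R)-2-(4-bromo-2-methoxyphenoxy)-1-(3,4-dimethoxyphenyl)propan-1-ol
Product: 18 target (1R,2R)-1-(3,4-dimethoxyphenyl)-2-{4-[(2S,3R,4R,5S)-5-(3,4-dimethoxyphenyl)-3,4-dimethyloxolan-2-yl]-2-methoxyphenoxy}propan-1-ol, via oxocarbenium ion 16 (not isolated), via arylzinc reagent 17 (not isolated)
Conditions: (4-FC6H4S)2 (1.5 equiv), Bu4NBF4, CH2Cl2, −78 °C, divided cell (carbon-felt anode, Pt cathode, TfOH in catholyte), constant current, 1.05 F/mol; current off, then 9, −78 °C; then 17 [from 15 (1.6 equiv): n-BuLi, then t-BuLi, then ZnBr2, THF, −78 °C], −78 to −20 °C; aq NH4Cl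
Reagents that add atoms: none
Why: Proposed new method: an electrochemically mediated cation-pool C-arylation. The anode oxidises only the disulfide to ArS(ArSSAr)+, so the dimethoxyarene never meets the electrode. This thiophile strips ArS from 9 at −78 °C and pools oxocarbenium ion 16 with no nucleophile present. The arylzinc 17 is then added and attacks the five-membered cation from the inside of its envelope, syn to the C3 methyl and anti to the C4 methyl and C5 aryl, forming the C2–aryl bond as (2S) with the aryl cis to C3-Me. Any O-capture by the zinc alkoxide gives an acetal that re-ionises under the zinc salts. The closest known reactions are anodic alkoxycarbenium and glycosyl cation pools from thioacetals, and the thermal Lewis-acid addition of arylzinc halides to 2-sulfonyloxolanes, which gives this same 2,3-cis-3,4-trans-4,5-cis array. New here are an organozinc nucleophile on a pooled oxolanyl cation and a lignan substrate that carries the whole side chain.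

## Compound list

1 | (R)-but-3-yn-2-ol | C#C[C@@H](C)O | starting material
2 | (R)-but-3-yn-2-yl methanesulfonate | C#C[C@@H](C)OS(C)(=O)=O | intermediate
3 | (P)-tributyl(buta-1,2-dien-1-yl)stannane | [H]C([Sn](CCCC)(CCCC)CCCC)=[C@]=C([H])C | intermediate
4 | 3,4-dimethoxybenzaldehyde | COc1ccc(C=O)cc1OC | starting material
5 | (1S,2R)-1-(3,4-dimethoxyphenyl)-2-methylbut-3-yn-1-ol | C#C[C@@H](C)[C@H](O)c1ccc(OC)c(OC)c1 | intermediate
6 | (1S,2R)-1-(3,4-dimethoxyphenyl)-2-methylbut-3-en-1-ol | C=C[C@@H](C)[C@H](O)c1ccc(OC)c(OC)c1 | intermediate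
7 | (3R,4S)-4-(3,4-dimethoxyphenyl)-4-hydroxy-2,3-dimethylbutanal (C2 epimers) | O=CC(C)[C@@H](C)[C@H](O)c1ccc(OC)c(OC)c1 | intermediate (not isolated)
8 | (3R,4R,5S)-5-(3,4-dimethoxyphenyl)-3,4-dimethyloxolan-2-ol (anomers) | OC1O[C@H](c2ccc(OC)c(OC)c2)[C@H](C)[C@H]1C | intermediate
9 | (3R,4R,5S)-5-(3,4-dimethoxyphenyl)-2-[(4-fluorophenyl)sulfanyl]-3,4-dimethyloxolane (anomers) | Fc1ccc(SC2O[C@H](c3ccc(OC)c(OC)c3)[C@H](C)[C@H]2C)cc1 | intermediate
10 | (S)-2-hydroxy-N,N-dimethylpropanamide | C[C@H](O)C(=O)N(C)C | starting material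
11 | (3,4-dimethoxyphenyl)magnesium bromide | COc1ccc([Mg]Br)cc1OC | starting material
12 | (S)-1-(3,4-dimethoxyphenyl)-2-hydroxypropan-1-one | COc1ccc(C(=O)[C@H](C)O)cc1OC | intermediate
13 | 4-bromo-2-methoxyphenol | COc1cc(Br)ccc1O | starting material
14 | (R)-2-(4-bromo-2-methoxyphenoxy)-1-(3,4-dimethoxyphenyl)propan-1-one | COc1ccc(C(=O)[C@@H](C)Oc2ccc(Br)cc2OC)cc1OC | intermediate
15 | (1R,2R)-2-(4-bromo-2-methoxyphenoxy)-1-(3,4-dimethoxyphenyl)propan-1-ol | COc1ccc([C@@H](O)[C@@H](C)Oc2ccc(Br)cc2OC)cc1OC | intermediate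
16 | (3R,4R,5S)-5-(3,4-dimethoxyphenyl)-3,4-dimethyl-4,5-dihydro-3H-furan-1-ium tetrafluoroborate (oxocarbenium ion) | C1=[O+][C@H](c2ccc(OC)c(OC)c2)[C@H](C)[C@H]1C.F[B-](F)(F)F | intermediate (not isolated)
17 | bromozinc aryl / lithium alkoxide reagent from 15 | COc1ccc([C@@H](O[Li])[C@@H](C)Oc2ccc([Zn]Br)cc2OC)cc1OC | intermediate (not isolated)
18 | (1R,2R)-1-(3,4-dimethoxyphenyl)-2-{4-[(2S,3R,4R,5S)-5-(3,4-dimethoxyphenyl)-3,4-dimethyloxolan-2-yl]-2-methoxyphenoxy}propan-1-ol | COc1ccc([C@@H](O)[C@@H](C)Oc2ccc([C@H]3O[C@H](c4ccc(OC)c(OC)c4)[C@H](C)[C@H]3C)cc2OC)cc1OC | target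

## Step count and risks

Total steps: 10. Longest linear sequence: 7 (steps 1–6, then 10); the side branch is 3 steps (7–9).

**Step 10 (the proposed new step).** Risks are the lifetime of cation 16, loss of H3 to the enol ether, O-capture by the alkoxide of 17, and the facial selectivity. The fallback uses the known sulfone route and no electrolysis. It sets out from lactol 8: benzenesulfinic acid and CaCl2 in CH2Cl2 give (3R,4R,5S)-2-(benzenesulfonyl)-5-(3,4-dimethoxyphenyl)-3,4-dimethyloxolane F1. This is ionised by the zinc halide in THF at rt while the arylzinc 17 (from 15) adds. It comes back to the route at 18.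

**Step 5.** Risks are the branched:linear ratio on an alkene with an allylic methyl group and the C3 epimer ratio after DBU. The fallback sets out from 6. 9-BBN then NaOH/H2O2 gives (1S,2R)-1-(3,4-dimethoxyphenyl)-2-methylbutane-1,4-diol F2. TEMPO/PhI(OAc)2 oxidative lactonisation gives (4R,5S)-5-(3,4-dimethoxyphenyl)-4-methyloxolan-2-one F3. LiHMDS/MeI at −78 °C methylates anti to the C4 methyl and gives (3R,4R,5S)-5-(3,4-dimethoxyphenyl)-3,4-dimethyloxolan-2-one F4. DIBAL-H at −78 °C then returns to the route at 8.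

**Step 9.** The risk is a modest threo:erythro ratio. The fallback sets out from 14. Chelation-controlled reduction with Zn(BH4)2 in Et2O gives the erythro alcohol (1S,2R)-2-(4-bromo-2-methoxyphenoxy)-1-(3,4-dimethoxyphenyl)propan-1-ol F5. Mitsunobu esterification with 4-nitrobenzoic acid inverts C1 and gives (1R,2R)-2-(4-bromo-2-methoxyphenoxy)-1-(3,4-dimethoxyphenyl)propyl 4-nitrobenzoate F6. K2CO3/MeOH then returns to the route at 15.

## Further compounds

F1 | step 10 | (3R,4R,5S)-2-(benzenesulfonyl)-5-(3,4-dimethoxyphenyl)-3,4-dimethyloxolane | O=S(=O)(c1ccccc1)C1O[C@H](c2ccc(OC)c(OC)c2)[C@H](C)[C@H]1C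
F2 | step 5 | (1S,2R)-1-(3,4-dimethoxyphenyl)-2-methylbutane-1,4-diol | OCC[C@@H](C)[C@H](O)c1ccc(OC)c(OC)c1
F3 | step 5 | (4R,5S)-5-(3,4-dimethoxyphenyl)-4-methyloxolan-2-one | O=C1C[C@@H](C)[C@H](O1)c2ccc(OC)c(OC)c2
F4 | step 5 | (3R,4R,5S)-5-(3,4-dimethoxyphenyl)-3,4-dimethyloxolan-2-one | O=C1O[C@H](c2ccc(OC)c(OC)c2)[C@H](C)[C@H]1C
F5 | step 9 | (1S,2R)-2-(4-bromo-2-methoxyphenoxy)-1-(3,4-dimethoxyphenyl)propan-1-ol | COc1ccc([C@H](O)[C@@H](C)Oc2ccc(Br)cc2OC)cc1OC
F6 | step 9 | (1R,2R)-2-(4-bromo-2-methoxyphenoxy)-1-(3,4-dimethoxyphenyl)propyl 4-nitrobenzoate | COc1ccc([C@@H](OC(=O)c3ccc(cc3)[N+](=O)[O-])[C@@H](C)Oc2ccc(Br)cc2OC)cc1OC
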